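**Assumption (one line):** the target is taken exactly as drawn, (3S,4R) in the lactone ring and (R) at the side-chain carbon C1', which places the C3 carboxyl and the C4 side chain cis on the lactone ring; 3,4,5-tris(benzyloxy)benzoic acid, 2,5-dihydrofuran and (2E)-3-(tributylstannyl)prop-2-en-1-ol are taken as purchasable.

Target numbering used below: lactone ring B = C1(=O)–O2–C3–C4–C4a–C8a; ring A = C4a–C5(OH)–C6(OH)–C7(OH)–C8(H)–C8a; side chain = C1'(CO2H)–CH2–CO2H on C4.

## The problem

The target is a 3,4-dihydroisocoumarin (ring B, a δ-lactone) fused to a pyrogallol ring (ring A), with three contiguous stereocentres: C3 (S, lactone oxygen and a carboxyl), C4 (R, benzylic) and the exocyclic C1' (R). The C3 carboxyl and the C4 side chain are cis on ring B, and C1' lies outside every ring, so its configuration cannot simply be relayed from the ring. C4 is flanked by two ortho substituents of ring A (the C5 oxygen and the lactone carbonyl), so any intermolecular bond formation between an aryl nucleophile and C4 is hindered. C3 and C1' are α to carboxyl groups and can epimerize. A free C3 hydroxyl would have competing acyl partners (the C1' carboxyl gives a γ-lactone), so the isochromanone should be closed unambiguously and never reopened. The free pyrogallol is air- and base-sensitive and has to be released last, without base. The enabling feature is that the carboxyl carbon on C3, then C3–C4–C1'–CH2, then the terminal carboxyl carbon form an adipic acid, i.e. an opened cyclohexene (ring C). Closed in the mind, ring C is fused to ring B across C3–C4, carries O2 on an allylic carbon (C3) and has the aryl group (on C4) and a carbonyl (on C1') trans on neighbouring carbons. That is the retron of an intramolecular Diels–Alder reaction in which the benzoate ester of ring B is the tether.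

## Retrosynthesis

**13 ⇒ 12 (three O–benzyl bonds).** The phenols are carried as benzyl ethers and released by hydrogenolysis in the last step. Methyl ethers would need Lewis acids that threaten the α-acyloxy acid at C3. The cut costs nothing in complexity, but it requires that no alkene is left at that stage and that the lactone is already in place.

**12 ⇒ 10 via 11 (carboxyl carbons rejoined).** The carboxyl carbon on C3 and the terminal carboxyl carbon of the CH2CO2H arm are joined into a cis ring alkene, and the C1' carboxyl is taken back to a formyl group. This turns the two ring centres and the exocyclic centre into three contiguous centres on a cis-fused tricycle, aldehyde 10. The forward reaction is an alkene cleavage plus aldehyde oxidation that must spare the arene and benzyl ethers and must not enolize C3 or C1'.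

**10 ⇒ 9 (retro-[4+2]; bonds C4a–C10b and C1–C2 of 10, i.e. C3–C4 and C1'–CH2 of the target).** The precursor 9 is achiral and has no ring other than ring A. Against the neighbouring cuts:
- An intermolecular cycloaddition of a 1-acyloxybutadiene with a cinnamate-type dienophile would join the oxygen-bearing diene terminus to the α-carbon, the wrong regiochemistry. The tether reverses this.
- Cutting only C4–C1' (Michael) or only C4–aryl leaves the three centres to be set one by one.

The forward reaction has to deliver a cis ring fusion (asked of the (Z)-dienyl ester), aryl trans to formyl (asked of the (E)-enal) and one enantiomer (asked of a chiral iminium catalyst).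

**9 ⇒ 8 ⇒ 6 + 7 (oxidation state; aryl–alkenyl bond).** The enal is unmasked last from allylic alcohol 8, so that no cycloaddition can run before the chiral catalyst is present. The aryl–alkenyl bond comes from a Stille coupling of iodide 6 with stannane 7. A Heck reaction is excluded by the diene. A free 2-carboxy-cinnamaldehyde would close to a phthalide by oxa-Michael addition, hence ester first and neutral coupling second. The forward reaction must couple at a di-ortho-substituted iodide without touching the diene.

**6 ⇒ 2 + 3 (acyl C–O bond).** The (Z)-dienyl ester comes from O-acylation of the cis-dienolate 5 obtained by base-induced ring opening of 2,5-dihydrofuran 3. The ring fixes the (Z) geometry, whereas the dienolate of crotonaldehyde would give mainly (E). The acyl partner is acid chloride 4 from acid 2.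

**2 ⇒ 1 (carbon–iodine bond).** Electrophilic iodination of 1; the two free positions are equivalent.

## Roads not taken

**Alternative 1:** (the most obvious) Cut the lactone C–O bond, the C4–aryl bond and the C1'–CH2 bond. Forward: copper-mediated conjugate addition of an aryl nucleophile derived from iodide 2 (as an ester) to the chiral-pool butenolide A1, anti to its ester group, then enolate alkylation with a bromoacetate to give γ-lactone A2, then translactonization to the isochromanone. The chosen plan is better for four reasons:
- The aryl nucleophile is di-ortho-substituted and adds sluggishly.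
- Alkylation anti to the aryl group sets C1' opposite to what A2 requires (aryl and CH2CO2R cis), so a corrective step is needed.
- The γ-to-δ lactone exchange needs a basic opening next to two epimerizable centres, and its position of equilibrium is open.
- The centres are set one per step instead of all at once.

**Alternative 2:** Cut the C3–H bond (reduction). Forward: asymmetric transfer hydrogenation of α-keto ester A3 with dynamic kinetic resolution through the enolizable benzylic C4; A3 would come from Michael addition of an arylpyruvate to a fumaric diester. The chosen plan is better for three reasons: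
- The resolution relates only C3 and C4; C1' is set without control in the Michael step and is not equilibrated.
- The hindered aryl group slows both steps.
- The new hydroxyl lactonizes fastest onto the C1' ester (γ-lactone) rather than onto the aryl ester, so the wrong ring forms first.

**Alternative 3:** Cut nothing in the chain but make it by ring fission. Forward: the fourteen carbons and the lactone of the target map onto ellagic acid A4; oxidative intradiol-type cleavage of one pyrogallol ring (peracid or a catechol dioxygenase) would give the ring-fission diacid A5, and hydrogenation of its two C=C bonds would give the skeleton. The chosen plan is better for two reasons: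
- The two rings of A4 are identical, so there is no basis for cleaving one only, or for stopping there.
- All three stereocentres would have to come from hydrogenation of a tetrasubstituted enol-lactone alkene and a trisubstituted alkene with no control element.

The chosen plan also ends in a carbon–carbon cleavage, but of a ring alkene whose three centres are already fixed.

Key step: step 5

## Route

**Step 1**
Reactants: 1 3,4,5-tris(benzyloxy)benzoic acid
Product: 2 3,4,5-tris(benzyloxy)-2-iodobenzoic acid
Conditions: N-iodosuccinimide (1.05 equiv), CF3CO2H (0.3 equiv), MeCN, rt, dark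
Reagents that add atoms: N-iodosuccinimide, O=C1CCC(=O)N1I
Why: Electrophilic aromatic iodination; the two free positions are equivalent and are activated by an ortho and a para benzyloxy group, so one equivalent of reagent should give the mono-iodide.

**Step 2**
Reactants: 2 3,4,5-tris(benzyloxy)-2-iodobenzoic acid; 3 2,5-dihydrofuran
Product: 6 (1Z)-buta-1,3-dien-1-yl 3,4,5-tris(benzyloxy)-2-iodobenzoate, via acyl chloride 4 (not isolated), via lithium (1Z)-buta-1,3-dien-1-olate 5 (not isolated)
Conditions: (a) 2, (COCl)2, DMF (cat.), CH2Cl2, 0 °C to rt, evaporate; (b) 3, n-BuLi (0.95 equiv to 3), THF, −78 to 0 °C, then 4 in THF, −78 °C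
Reagents that add atoms: none
Why: Lithiation of 2,5-dihydrofuran at C2 and β-elimination of the ring oxygen (cycloreversion) give the cis-dienolate because the ring holds O and C3 cis; O-acylation of this aldehyde dienolate by the aroyl chloride (enolate O-acylation) then gives the (Z)-dienyl ester.

**Step 3**
Reactants: 6 (1Z)-buta-1,3-dien-1-yl 3,4,5-tris(benzyloxy)-2-iodobenzoate; 7 (2E)-3-(tributylstannyl)prop-2-en-1-ol
Product: 8 (1Z)-buta-1,3-dien-1-yl 3,4,5-tris(benzyloxy)-2-[(1E)-3-hydroxyprop-1-en-1-yl]benzoate
Conditions: Pd2(dba)3 (2.5 mol %), AsPh3 (20 mol %), CuI (10 mol %), DMF, 40 °C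
Reagents that add atoms: none
Why: Copper-assisted Stille coupling with retention of the (E)-alkenyl geometry under neutral conditions that spare the enol ester and tolerate the free hydroxyl; fast transmetalation should outrun arylpalladation of the diene, which needs the unfavoured E rotamer of the ester.

**Step 4**
Reactants: 8 (1Z)-buta-1,3-dien-1-yl 3,4,5-tris(benzyloxy)-2-[(1E)-3-hydroxyprop-1-en-1-yl]benzoate
Product: 9 (1Z)-buta-1,3-dien-1-yl 3,4,5-tris(benzyloxy)-2-[(1E)-3-oxoprop-1-en-1-yl]benzoate
Conditions: MnO2 (activated, 15 equiv), CH2Cl2, rt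
Reagents that add atoms: none
Why: Allylic alcohol oxidation with MnO2 is selective, base-free and leaves the dienyl ester and both alkene geometries untouched; the dienophile is unmasked only now, directly before the catalysed cycloaddition.

**Step 5**
Reactants: 9 (1Z)-buta-1,3-dien-1-yl 3,4,5-tris(benzyloxy)-2-[(1E)-3-oxoprop-1-en-1-yl]benzoate
Product: 10 (1R,4aR,10bR)-8,9,10-tris(benzyloxy)-6-oxo-1,2,4a,10b-tetrahydro-6H-benzo[c]chromene-1-carbaldehyde
Conditions: (2R,5R)-5-benzyl-2-tert-butyl-3-methylimidazolidin-4-one·CF3CO2H (20 mol %), MeCN/H2O 98:2, 0 °C to rt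
Reagents that add atoms: none
Why: The amine salt condenses with the enal of 9 to an (E)-configured unsaturated iminium ion whose lowered LUMO engages the tethered 1-acyloxydiene in a concerted, asynchronous [4+2] cycloaddition, and hydrolysis releases 10 and the catalyst. The closest known reaction type is the imidazolidinone-catalysed intramolecular Diels–Alder reaction of trienals, combined with the known behaviour of (Z)-dienes in intramolecular Diels–Alder reactions, which give cis-fused products only. Two rings close at once: the cyclohexene (ring C) by suprafacial [4+2] addition through bonds C4a–C10b and C1–C2, and the δ-lactone (ring B) as the six-membered ring spanned by the four-atom benzoate tether when C4a–C10b forms. At C4a and C10b the ester oxygen occupies the inside (Z) position of the diene terminus and can reach the aryl group only when the aryl group is exo, which gives the cis ring fusion. At C1 the (E)-geometry of the enal is transferred suprafacially, so the formyl group is trans to the aryl group and endo, the orientation that iminium catalysis also prefers, so tether geometry and endo preference lead to the same single diastereomer. The benzyl group of the (2R,5R) catalyst shields the Si face at the α-carbon of the iminium ion, the diene adds to the Re face, and this sets C1 as R and with it C10b and C4a. The regiochemistry, which an intermolecular reaction would deliver the other way round, is fixed by the tether. The only selectivity left to the catalyst is therefore facial, and it needs the uncatalysed background to be negligible, which an unactivated enal with a (Z)-diene and an ester tether should ensure at room temperature.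

**Step 6**
Reactants: 10 (1R,4aR,10bR)-8,9,10-tris(benzyloxy)-6-oxo-1,2,4a,10b-tetrahydro-6H-benzo[c]chromene-1-carbaldehyde
Product: 12 (2R)-2-[(3S,4R)-5,6,7-tris(benzyloxy)-3-carboxy-1-oxo-3,4-dihydro-1H-isochromen-4-yl]butanedioic acid, via trialdehyde 11 (not isolated)
Conditions: OsO4 (2 mol %), NaIO4 (4 equiv), 2,6-lutidine (2 equiv), 1,4-dioxane/H2O 3:1, rt; then NaClO2, NaH2PO4, 2-methyl-2-butene, t-BuOH/H2O, 0 °C to rt
Reagents that add atoms: osmium tetroxide, O=[Os](=O)(=O)=O; sodium periodate, [Na+].[O-]I(=O)(=O)=O; sodium chlorite, [Na+].[O-]Cl=O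
Why: Lemieux–Johnson cleavage of the only alkene gives the trialdehyde, and Pinnick oxidation under weakly acidic buffered conditions with a hypochlorite scavenger takes all three formyl groups to carboxyl groups without opening the lactone; no stereocentre is made, and the short-lived aldehydes are not exposed to strong base.

**Step 7**
Reactants: 12 (2R)-2-[(3S,4R)-5,6,7-tris(benzyloxy)-3-carboxy-1-oxo-3,4-dihydro-1H-isochromen-4-yl]butanedioic acid
Product: 13 (2R)-2-[(3S,4R)-3-carboxy-5,6,7-trihydroxy-1-oxo-3,4-dihydro-1H-isochromen-4-yl]butanedioic acid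
Conditions: H2 (1 atm), 10% Pd/C, THF/MeOH 1:1, rt; filtration and evaporation under argon
Reagents that add atoms: none
Why: Hydrogenolysis of the three aryl benzyl ethers under neutral conditions; no other reducible group remains, the lactone C–O bond is not benzylic, and the base-free work-up avoids epimerization, lactone migration and oxidation of the pyrogallol.

## Compound list

1 | 3,4,5-tris(benzyloxy)benzoic acid | OC(=O)c1cc(OCc2ccccc2)c(OCc2ccccc2)c(OCc2ccccc2)c1 | starting material
2 | 3,4,5-tris(benzyloxy)-2-iodobenzoic acid | OC(=O)c1cc(OCc2ccccc2)c(OCc2ccccc2)c(OCc2ccccc2)c1I | intermediate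
3 | 2,5-dihydrofuran | C1C=CCO1 | starting material
4 | 3,4,5-tris(benzyloxy)-2-iodobenzoyl chloride | ClC(=O)c1cc(OCc2ccccc2)c(OCc2ccccc2)c(OCc2ccccc2)c1I | intermediate (not isolated)
5 | lithium (1Z)-buta-1,3-dien-1-olate | [Li+].[O-]/C=C\C=C | intermediate (not isolated)
6 | (1Z)-buta-1,3-dien-1-yl 3,4,5-tris(benzyloxy)-2-iodobenzoate | C=C\C=C/OC(=O)c1cc(OCc2ccccc2)c(OCc2ccccc2)c(OCc2ccccc2)c1I | intermediate
7 | (2E)-3-(tributylstannyl)prop-2-en-1-ol | CCCC[Sn](CCCC)(CCCC)/C=C/CO | starting material
8 | (1Z)-buta-1,3-dien-1-yl 3,4,5-tris(benzyloxy)-2-[(1E)-3-hydroxyprop-1-en-1-yl]benzoate | OC/C=C/c1c(OCc2ccccc2)c(OCc2ccccc2)c(OCc2ccccc2)cc1C(=O)O/C=C\C=C | intermediate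
9 | (1Z)-buta-1,3-dien-1-yl 3,4,5-tris(benzyloxy)-2-[(1E)-3-oxoprop-1-en-1-yl]benzoate | O=C/C=C/c1c(OCc2ccccc2)c(OCc2ccccc2)c(OCc2ccccc2)cc1C(=O)O/C=C\C=C | intermediate
10 | (1R,4aR,10bR)-8,9,10-tris(benzyloxy)-6-oxo-1,2,4a,10b-tetrahydro-6H-benzo[c]chromene-1-carbaldehyde | O=C[C@@H]1CC=C[C@H]2OC(=O)c3cc(OCc4ccccc4)c(OCc4ccccc4)c(OCc4ccccc4)c3[C@@H]12 | intermediate
11 | (2R)-2-[(3S,4R)-5,6,7-tris(benzyloxy)-3-formyl-1-oxo-3,4-dihydro-1H-isochromen-4-yl]butanedial | O=CC[C@@H](C=O)[C@@H]1c2c(cc(OCc3ccccc3)c(OCc3ccccc3)c2OCc3ccccc3)C(=O)O[C@@H]1C=O | intermediate (not isolated)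
12 | (2R)-2-[(3S,4R)-5,6,7-tris(benzyloxy)-3-carboxy-1-oxo-3,4-dihydro-1H-isochromen-4-yl]butanedioic acid | O=C(O)C[C@@H](C(=O)O)[C@@H]1c2c(cc(OCc3ccccc3)c(OCc3ccccc3)c2OCc3ccccc3)C(=O)O[C@@H]1C(=O)O | intermediate
13 | (2R)-2-[(3S,4R)-3-carboxy-5,6,7-trihydroxy-1-oxo-3,4-dihydro-1H-isochromen-4-yl]butanedioic acid | O=C(O)C[C@@H](C(=O)O)[C@@H]1c2c(cc(O)c(O)c2O)C(=O)O[C@@H]1C(=O)O | target

## Step count and least certain steps

Total: 7 steps. Longest linear sequence: 7 steps (1 to 13).

**Step 5 (key step).** The cycloaddition may be too slow, for three reasons: the ester must turn into its unfavoured rotamer, the (Z)-diene must reach its s-cis form, and the twisted, electron-rich aryl group lowers the electrophilicity of the iminium ion. Slow turnover would let acyl transfer from the enol ester to the amine or to water compete, heating would open an uncatalysed pathway and erode facial control, and the allylic benzoate of the product could eliminate.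

The fallback replaces catalyst control by auxiliary control with stronger Lewis-acid activation, sets out from enal 9 and returns at triacid 12:
- Chlorite oxidation of 9 gives (2E)-3-[2,3,4-tris(benzyloxy)-6-{[(1Z)-buta-1,3-dien-1-yloxy]carbonyl}phenyl]prop-2-enoic acid F1.
- Pivaloyl chloride and Et3N convert it into the mixed pivalic anhydride F2 (not isolated), which acylates (4R)-4-benzyl-1,3-oxazolidin-2-one in the presence of LiCl to give the trienimide F3.
- Me2AlCl (1.4 equiv, CH2Cl2, −30 °C) forms the chelated s-cis acyl oxazolidinone, whose Re face at the α-carbon lies anti to the benzyl group. Under the same geometric constraints of (Z)-diene and (E)-dienophile, the cycloaddition should give the imide cycloadduct F4.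
- The conditions of step 6 convert F4 through the dialdehyde imide F5 (not isolated) into the diacid imide F6.
- LiOH/H2O2 (THF/H2O, 0 °C) removes the auxiliary to give 12.

**Step 3.** Oxidative addition at the di-ortho-substituted iodide may be slow, so that protodeiodination or intramolecular arylpalladation of the dienyl ester competes. The fallback makes the aryl–alkenyl bond before any diene is present, sets out from acid 2 and returns at 8. Stille coupling of 2 with 7 under the conditions of step 3 gives 3,4,5-tris(benzyloxy)-2-[(1E)-3-hydroxyprop-1-en-1-yl]benzoic acid F7. F7 is not a Michael acceptor and cannot close to a phthalide. Ruthenium-catalysed anti-Markovnikov trans-addition of the carboxyl group of F7 to but-1-en-3-yne (Ru(η3-CH2C(CH3)CH2)2(Ph2P(CH2)4PPh2), toluene, 50 °C) installs the (Z)-dienyl ester and gives 8.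

**Step 2.** C-acylation or γ-acylation of the dienolate, proton return to give 2,3-dihydrofuran instead of ring opening, or leakage to the (E)-dienyl ester may lower the yield or the geometric purity. The fallback replaces enolate acylation by catalytic hydro-oxycarbonylation of an enyne, sets out from acid 2 and returns at 6. Acid 2 is added directly to but-1-en-3-yne with the same divalent ruthenium catalyst as above (toluene, 50 °C); this reaction type gives (Z)-enol esters by trans-addition. It makes no new compound, F0.

**Step 6.** The trialdehyde may epimerize at C3 (α-acyloxy aldehyde) or at C1', condense with itself, or the free arene position may be chlorinated during the chlorite stage. The fallback changes the order of events so that no trialdehyde accumulates, sets out from 10 and returns at 12. Chlorite oxidation of 10 alone gives (1R,4aR,10bR)-8,9,10-tris(benzyloxy)-6-oxo-1,2,4a,10b-tetrahydro-6H-benzo[c]chromene-1-carboxylic acid F8, an isolable acid whose crystallization could also raise the enantiomeric purity. Osmium-catalysed oxidative cleavage with KHSO5 (as 2KHSO5·KHSO4·K2SO4) in DMF at rt then takes the alkene of F8 directly to the two carboxyl groups of 12.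

## Further compounds

F1 | step 5 | (2E)-3-[2,3,4-tris(benzyloxy)-6-{[(1Z)-buta-1,3-dien-1-yloxy]carbonyl}phenyl]prop-2-enoic acid | OC(=O)/C=C/c1c(OCc2ccccc2)c(OCc2ccccc2)c(OCc2ccccc2)cc1C(=O)O/C=C\C=C
F2 | step 5 | mixed anhydride of F1 with 2,2-dimethylpropanoic acid | CC(C)(C)C(=O)OC(=O)/C=C/c1c(OCc2ccccc2)c(OCc2ccccc2)c(OCc2ccccc2)cc1C(=O)O/C=C\C=C
F3 | step 5 | (1Z)-buta-1,3-dien-1-yl 3,4,5-tris(benzyloxy)-2-{(1E)-3-[(4R)-4-benzyl-2-oxo-1,3-oxazolidin-3-yl]-3-oxoprop-1-en-1-yl}benzoate | O=C(/C=C/c1c(OCc2ccccc2)c(OCc2ccccc2)c(OCc2ccccc2)cc1C(=O)O/C=C\C=C)N1[C@H](Cc2ccccc2)COC1=O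
F4 | step 5 | (4R)-4-benzyl-3-{[(1R,4aR,10bR)-8,9,10-tris(benzyloxy)-6-oxo-1,2,4a,10b-tetrahydro-6H-benzo[c]chromen-1-yl]carbonyl}-1,3-oxazolidin-2-one | O=C([C@@H]1CC=C[C@H]2OC(=O)c3cc(OCc4ccccc4)c(OCc4ccccc4)c(OCc4ccccc4)c3[C@@H]12)N1[C@H](Cc2ccccc2)COC1=O
F5 | step 5 | (3R)-3-[(3S,4R)-5,6,7-tris(benzyloxy)-3-formyl-1-oxo-3,4-dihydro-1H-isochromen-4-yl]-4-[(4R)-4-benzyl-2-oxo-1,3-oxazolidin-3-yl]-4-oxobutanal | O=CC[C@@H](C(=O)N1[C@H](Cc2ccccc2)COC1=O)[C@@H]1c2c(cc(OCc3ccccc3)c(OCc3ccccc3)c2OCc3ccccc3)C(=O)O[C@@H]1C=O
F6 | step 5 | (3R)-3-[(3S,4R)-5,6,7-tris(benzyloxy)-3-carboxy-1-oxo-3,4-dihydro-1H-isochromen-4-yl]-4-[(4R)-4-benzyl-2-oxo-1,3-oxazolidin-3-yl]-4-oxobutanoic acid | O=C(O)C[C@@H](C(=O)N1[C@H](Cc2ccccc2)COC1=O)[C@@H]1c2c(cc(OCc3ccccc3)c(OCc3ccccc3)c2OCc3ccccc3)C(=O)O[C@@H]1C(=O)O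
F7 | step 3 | 3,4,5-tris(benzyloxy)-2-[(1E)-3-hydroxyprop-1-en-1-yl]benzoic acid | OC/C=C/c1c(OCc2ccccc2)c(OCc2ccccc2)c(OCc2ccccc2)cc1C(=O)O
F0 | step 2 | none | none
F8 | step 6 | (1R,4aR,10bR)-8,9,10-tris(benzyloxy)-6-oxo-1,2,4a,10b-tetrahydro-6H-benzo[c]chromene-1-carboxylic acid | O=C(O)[C@@H]1CC=C[C@H]2OC(=O)c3cc(OCc4ccccc4)c(OCc4ccccc4)c(OCc4ccccc4)c3[C@@H]12
A1 | alternative 1 | benzyl (2S)-5-oxo-2,5-dihydrofuran-2-carboxylate | O=C1C=C[C@@H](C(=O)OCc2ccccc2)O1
A2 | alternative 1 | benzyl (2S,3R,4R)-3-[2-(benzyloxycarbonyl)-4,5,6-tris(benzyloxy)phenyl]-4-[2-(benzyloxy)-2-oxoethyl]-5-oxooxolane-2-carboxylate | O=C(OCc1ccccc1)C[C@H]2C(=O)O[C@H](C(=O)OCc3ccccc3)[C@H]2c4c(OCc5ccccc5)c(OCc5ccccc5)c(OCc5ccccc5)cc4C(=O)OCc6ccccc6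
A3 | alternative 2 | tribenzyl 2-[2-(benzyloxycarbonyl)-4,5,6-tris(benzyloxy)phenyl]-1-oxobutane-1,3,4-tricarboxylate (mixture of epimers at both enolizable centres) | O=C(OCc1ccccc1)C(=O)C(c1c(OCc2ccccc2)c(OCc2ccccc2)c(OCc2ccccc2)cc1C(=O)OCc1ccccc1)C(C(=O)OCc1ccccc1)CC(=O)OCc1ccccc1
A4 | alternative 3 | ellagic acid | O=C1Oc2c(O)c(O)cc3C(=O)Oc4c(O)c(O)cc1c4c23
A5 | alternative 3 | mono-ring-fission diacid of ellagic acid (isocoumarin-3-carboxylic acid fused to a 3-(carboxymethylidene)chroman-2-one lactone) | O=C1OC(C(=O)O)=C2/C(=C\C(=O)O)C(=O)Oc3c(O)c(O)cc1c23
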